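**Retrosynthetic overview**
- The strategy rests on ring B (C5–C10) being a masked (S)-carvone: C9 is the enone carbonyl, C7=C8 with C17 is the enone alkene, C5 is the carvone stereocentre, and its isopropenyl group is C4 with C18 and C19.
- Side chain: C14–C15 by Horner–Wadsworth–Emmons olefination of a C13 methyl ketone; C12–C13–C16 by bromoacetone alkylation of a C11 borane; C11 by methylenation of the C9 ketone; O6 by γ-oxidation of the 7-en-9-one.
- Ring A: the C3–C4 bond is cut as a conjugate addition of a tertiary C4 radical (hydrogen atom transfer to the oxidised isopropenyl group) onto a C1–C3 acrylate unit attached at C10.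
- Ring order: ring B is bought (carvone), C20 and C1–C3 are put on C10 by two enolate alkylations, ring A is closed onto ring B, then the side chain is grown from C9.

Key step: step 7

Remark on the chemistry: labdane numbering is used for all compounds, including the monocyclic ones. The target is read as an ent-labdane; as drawn in the usual orientation it has 10α-CH3 (C20), 5β-H, 4α-CH3 (C19, axial), 4β-CH2OH (C18, equatorial), 6β-OH (equatorial) and 9β-H (side chain equatorial, cis to C20).

**Route**

Step 1
Reactants: 1 (S)-(+)-carvone
Product: 2 (S)-10-chlorocarvone, i.e. (S)-5-(3-chloroprop-1-en-2-yl)-2-methylcyclohex-2-en-1-one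
Conditions: Ca(OCl)2, solid CO2, CH2Cl2/H2O, 0 °C
Reagents that add atoms: calcium hypochlorite, [Ca+2].[O-]Cl.[O-]Cl
Why: Ene-type allylic chlorination by HOCl made in the flask attacks only the electron-rich 1,1-disubstituted alkene and regenerates it as a 2-(chloromethyl)vinyl group, leaving the enone and the C5 stereocentre untouched.

Step 2
Reactants: 2 (S)-10-chlorocarvone
Product: 3 (S)-10-acetoxycarvone
Conditions: KOAc, Bu4NI (cat.), DMF, 60 °C
Reagents that add atoms: potassium acetate, CC(=O)[O-].[K+]
Why: SN2 displacement of the primary allylic chloride by acetate with iodide catalysis; direct and allylic (SN2′) attack lead to the same product.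

Step 3
Reactants: 3 (S)-10-acetoxycarvone
Product: 4 (S)-10-hydroxycarvone
Conditions: K2CO3 (cat.), MeOH, 0 °C
Reagents that add atoms: none
Why: Base-catalysed transesterification (methanolysis) frees the primary allylic alcohol under conditions too mild to isomerise the enone.

Step 4
Reactants: 4 (S)-10-hydroxycarvone
Product: 5 (S)-10-(tert-butyldiphenylsilyloxy)carvone
Conditions: TBDPSCl, imidazole, DMF, rt
Reagents that add atoms: tert-butyl(chloro)diphenylsilane, CC(C)(C)[Si](Cl)(c1ccccc1)c1ccccc1
Why: Imidazole-promoted silylation of a primary alcohol; the TBDPS group is chosen because it survives every later step up to the last and its bulk is used to steer C4 in step 7.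

Step 5
Reactants: 5 (S)-10-(tert-butyldiphenylsilyloxy)carvone
Product: 7 C10-methyl ketone (C20 installed; both C10 epimers), via lithium dienolate 6 (not isolated)
Conditions: LiN(iPr)2 (LDA), THF, −78 °C; MeI, −78 to −20 °C
Reagents that add atoms: iodomethane, CI
Why: Kinetic deprotonation by the hindered amide at the α′ carbon (C10) gives the cross-conjugated enolate, and its SN2 methylation installs C20; the C10 configuration is irrelevant because the centre is re-enolised in step 6.

Step 6
Reactants: 7 C10-methyl ketone; 8 methyl 2-(bromomethyl)acrylate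
Product: 10 cyclisation precursor (C10 quaternary ketone: C20 methyl cis and the 2-(methoxycarbonyl)allyl group trans to the C5 substituent), via lithium enolate 9 (not isolated)
Conditions: LiN(iPr)2 (LDA), THF/DMPU, −78 °C; 8, −78 to −40 °C
Reagents that add atoms: none
Why: Enolate alkylation with the activated allylic bromide creates the C10 quaternary centre; the electrophile approaches the enolate face anti to the bulky C5 substituent, so the C1–C3 unit ends trans to it and C20 cis, the arrangement that becomes the trans ring fusion.

Step 7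
Reactants: 10 cyclisation precursor
Product: 11 trans-decalin enone ester (methyl 18-silyloxy-9-oxo-ent-drim-7-ene-2-carboxylate type; 4α-CH3, 4β-CH2OTBDPS, 5β-H, 10α-CH3; both C2 epimers)
Conditions: Fe(acac)3 (30 mol %), PhSiH3, EtOH/ethylene glycol, 60 °C
Reagents that add atoms: none
Why: The trivalent iron hydride formed from Fe(acac)3 and PhSiH3 transfers a hydrogen atom to the terminal CH2 of the electron-rich 1,1-disubstituted allyl silyl ether alkene (this CH2 becomes the C19 methyl), and the resulting nucleophilic tertiary C4 radical adds to the unsubstituted acrylate terminus C3; the C2 α-ester radical is then reduced by divalent iron and protonated by ethanol. The closest known reaction type is the iron-hydride HAT reductive olefin coupling (Giese-type conjugate addition of an alkene-derived tertiary radical to an acrylate), used here intramolecularly. Ring A is closed in a 6-endo-trig mode through a chair transition state, the 5-exo alternative being an anti-Michael attack on the substituted acrylate carbon. The ring fusion is already fixed as trans by C5 and C10, whose two arms are both equatorial on ring B; the new C4 centre is controlled by allylic-type strain in the planar radical, which turns the bulky CH2OTBDPS group toward H5 (the future equatorial 4β site) and leaves the small new methyl next to the axial C10 methyl (4α), while C2 forms as both epimers and is removed in step 9. The step needs hydrogen atom transfer to the allyl silyl ether alkene in preference to the enone and the acrylate, and it needs this C4 face selectivity; the electron-rich, unhindered character of that alkene and the size of the TBDPS group are expected to secure both, and the neutral conditions leave the β-silyloxy group and the enone intact.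

Step 8
Reactants: 11 trans-decalin enone ester
Product: 12 C2 carboxylic acid (both C2 epimers)
Conditions: LiOH, THF/MeOH/H2O, 40 °C; then aq. HCl to pH 3
Reagents that add atoms: lithium hydroxide, [Li+].[OH-]
Why: Saponification of the unhindered secondary methyl ester; the neopentyl TBDPS ether and the enone tolerate aqueous LiOH.

Step 9
Reactants: 12 C2 carboxylic acid
Product: 14 bicyclic enone (18-tert-butyldiphenylsilyloxy-ent-drim-7-en-9-one type), via Barton ester 13 (not isolated)
Conditions: N-hydroxypyridine-2-thione, DCC, DMAP (cat.), CH2Cl2, rt, dark; then t-BuSH, visible light, PhH, rt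
Reagents that add atoms: none
Why: Barton reductive decarboxylation: the thiohydroxamate ester fragments in a radical chain to the secondary C2 radical, which takes hydrogen from the thiol, so the C2 stereocentre is erased and one compound results.

Step 10
Reactants: 14 bicyclic enone
Product: 15 trimethylsilyl dienol ether (9-silyloxy-6,8-diene)
Conditions: TMSOTf, Et3N, CH2Cl2, 0 °C
Reagents that add atoms: trimethylsilyl trifluoromethanesulfonate, C[Si](C)(C)OS(=O)(=O)C(F)(F)F
Why: Soft enolisation (O-silylation, then amine deprotonation): C10 is quaternary, so only γ-deprotonation at C6 is possible and the linear 2-silyloxy diene C9=C8–C7=C6 must form.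

Step 11
Reactants: 15 trimethylsilyl dienol ether
Product: 17 6β-hydroxy-7-en-9-one, via silyloxy epoxide 16 (not isolated)
Conditions: mCPBA, CH2Cl2, −20 °C; aq. NaHCO3/Na2S2O3 work-up
Reagents that add atoms: meta-chloroperbenzoic acid, OOC(=O)c1cccc(Cl)c1
Why: Vinylogous Rubottom oxidation: the peracid epoxidises the terminal C6=C7 bond of the dienol ether (C8 is fully substituted) from the β face, opposite the axial C19 and C20 methyls that both flank the α face of C6, and opening of the silyloxy epoxide with loss of silicon returns the enone with the equatorial 6β-hydroxyl.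

Step 12
Reactants: 17 6β-hydroxy-7-en-9-one
Product: 18 6β-(tert-butyldimethylsilyloxy)-7-en-9-one
Conditions: TBSOTf, 2,6-lutidine, CH2Cl2, −78 to 0 °C
Reagents that add atoms: tert-butyldimethylsilyl trifluoromethanesulfonate, CC(C)(C)[Si](C)(C)OS(=O)(=O)C(F)(F)F
Why: Silylation of the hindered secondary allylic alcohol with a silyl triflate and a non-nucleophilic base protects O6 against the organolithium and the bases of the following steps.

Step 13
Reactants: 18 6β-(tert-butyldimethylsilyloxy)-7-en-9-one
Product: 19 C9 tertiary β-hydroxysilane (9β-CH2SiMe3, 9α-OH expected)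
Conditions: Me3SiCH2Li, THF, −78 to 0 °C; H2O
Reagents that add atoms: (trimethylsilyl)methyllithium, [Li]C[Si](C)(C)C
Why: Addition half of a Peterson olefination: the α-silyl carbanion adds 1,2 to the C9 ketone, which has no α-hydrogen, from the β face anti to the axial C10 methyl; the carbinol configuration is lost in step 14.

Step 14
Reactants: 19 C9 tertiary β-hydroxysilane
Product: 20 7,9(11)-diene (exocyclic C9=C11 methylene)
Conditions: KH, THF, 0 °C to rt
Reagents that add atoms: none
Why: Base-mediated syn elimination of the potassium β-silyl alkoxide (Peterson elimination) gives the exocyclic alkene and avoids acid, which would ionise the tertiary allylic alcohol.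

Step 15
Reactants: 20 7,9(11)-diene; 21 bromoacetone
Product: 23 C13 methyl ketone (9β-H; side chain C11–C12–C13(=O)–C16), via B-alkyl-9-BBN 22 (not isolated)
Conditions: 9-BBN, THF, 0 to 50 °C; then 21, potassium 2,6-di-tert-butylphenoxide, THF, 0 °C to rt
Reagents that add atoms: none
Why: Hydroboration puts boron on the terminal C11 and delivers hydrogen to C9 from the β face opposite the axial C10 methyl (setting 9β-H); the hindered phenoxide then forms the bromoacetone enolate, which gives a boron ate complex that undergoes 1,2-migration of the primary alkyl group with loss of bromide (organoborane α-alkylation of an α-bromo ketone).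

Step 16
Reactants: 23 C13 methyl ketone; 24 trimethyl phosphonoacetate
Product: 25 bis-silyl ether of the target (13E enoate)
Conditions: NaH, THF, 0 to 50 °C; chromatographic removal of the Z isomer
Reagents that add atoms: none
Why: Horner–Wadsworth–Emmons olefination of the methyl ketone with the stabilised phosphonate anion should favour the E enoate (ester trans to the larger C12 chain), the minor Z isomer being separable.

Step 17
Reactants: 25 bis-silyl ether of the target
Product: 26 CNP0149445.1, methyl ent-6α,18-dihydroxylabda-7,13E-dien-15-oate (as drawn: 6β-OH, 4β-CH2OH)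
Conditions: Bu4NF, AcOH, THF, rt to 45 °C
Reagents that add atoms: none
Why: Fluoride-driven cleavage of both silyl ethers (Si–F bond formation), with acetic acid buffering to keep the enoate and the allylic alcohol away from basic alkoxide.

**Compound list**
1 | (S)-(+)-carvone | CC1=CC[C@@H](CC1=O)C(C)=C | starting material
2 | (S)-10-chlorocarvone | O=C1C(C)=CC[C@H](C(=C)CCl)C1 | intermediate
3 | (S)-10-acetoxycarvone | O=C1C(C)=CC[C@H](C(=C)COC(C)=O)C1 | intermediate
4 | (S)-10-hydroxycarvone | O=C1C(C)=CC[C@H](C(=C)CO)C1 | intermediate
5 | (S)-10-(tert-butyldiphenylsilyloxy)carvone | O=C1C(C)=CC[C@H](C(=C)CO[Si](c2ccccc2)(c2ccccc2)C(C)(C)C)C1 | intermediate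
6 | lithium cross-conjugated dienolate of 5 (not isolated) | [Li]OC1=C[C@@H](C(=C)CO[Si](c2ccccc2)(c2ccccc2)C(C)(C)C)CC=C1C | intermediate
7 | C10-methyl ketone (C20 installed, both C10 epimers) | O=C1C(C)=CC[C@H](C(=C)CO[Si](c2ccccc2)(c2ccccc2)C(C)(C)C)C1C | intermediate
8 | methyl 2-(bromomethyl)acrylate | COC(=O)C(=C)CBr | starting material
9 | lithium enolate of 7 (not isolated) | [Li]OC1=C(C)[C@@H](C(=C)CO[Si](c2ccccc2)(c2ccccc2)C(C)(C)C)CC=C1C | intermediate
10 | cyclisation precursor, C10-methyl-C10-[2-(methoxycarbonyl)allyl] silyloxycarvone (allyl unit trans to the C5 substituent) | O=C1C(C)=CC[C@H](C(=C)CO[Si](c2ccccc2)(c2ccccc2)C(C)(C)C)[C@@]1(C)CC(=C)C(=O)OC | intermediate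
11 | trans-decalin enone with C2 methyl ester (C2 epimers) | O=C1C(C)=CC[C@@H]2[C@@](C)(CO[Si](c3ccccc3)(c3ccccc3)C(C)(C)C)CC(C(=O)OC)C[C@@]12C | intermediate
12 | trans-decalin enone C2 carboxylic acid (C2 epimers) | O=C1C(C)=CC[C@@H]2[C@@](C)(CO[Si](c3ccccc3)(c3ccccc3)C(C)(C)C)CC(C(=O)O)C[C@@]12C | intermediate
13 | Barton (2-thioxopyridin-1-yl) ester of 12 (not isolated) | O=C1C(C)=CC[C@@H]2[C@@](C)(CO[Si](c3ccccc3)(c3ccccc3)C(C)(C)C)CC(C(=O)On3ccccc3=S)C[C@@]12C | intermediate
14 | 18-(tert-butyldiphenylsilyloxy)-ent-drim-7-en-9-one type bicyclic enone | O=C1C(C)=CC[C@@H]2[C@@](C)(CO[Si](c3ccccc3)(c3ccccc3)C(C)(C)C)CCC[C@@]12C | intermediate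
15 | 9-trimethylsilyloxy-6,8-diene (silyl dienol ether) | C[Si](C)(C)OC1=C(C)C=C[C@@H]2[C@@](C)(CO[Si](c3ccccc3)(c3ccccc3)C(C)(C)C)CCC[C@@]12C | intermediate
16 | 6β,7β-epoxy-9-trimethylsilyloxy-8-ene (not isolated) | C[Si](C)(C)OC1=C(C)[C@H]3O[C@H]3[C@@H]2[C@@](C)(CO[Si](c4ccccc4)(c4ccccc4)C(C)(C)C)CCC[C@@]12C | intermediate
17 | 6β-hydroxy-7-en-9-one | O=C1C(C)=C[C@@H](O)[C@@H]2[C@@](C)(CO[Si](c3ccccc3)(c3ccccc3)C(C)(C)C)CCC[C@@]12C | intermediate
18 | 6β-(tert-butyldimethylsilyloxy)-7-en-9-one | O=C1C(C)=C[C@@H](O[Si](C)(C)C(C)(C)C)[C@@H]2[C@@](C)(CO[Si](c3ccccc3)(c3ccccc3)C(C)(C)C)CCC[C@@]12C | intermediate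
19 | C9 tertiary β-hydroxysilane (9β-CH2SiMe3, 9α-OH) | C[Si](C)(C)C[C@@]1(O)C(C)=C[C@@H](O[Si](C)(C)C(C)(C)C)[C@@H]2[C@@](C)(CO[Si](c3ccccc3)(c3ccccc3)C(C)(C)C)CCC[C@@]12C | intermediate
20 | 7,9(11)-diene | C=C1C(C)=C[C@@H](O[Si](C)(C)C(C)(C)C)[C@@H]2[C@@](C)(CO[Si](c3ccccc3)(c3ccccc3)C(C)(C)C)CCC[C@@]12C | intermediate
21 | bromoacetone | CC(=O)CBr | starting material
22 | C11 B-alkyl-9-borabicyclo[3.3.1]nonane, 9β-H (not isolated) | C(B1C2CCCC1CCC2)[C@@H]1C(C)=C[C@@H](O[Si](C)(C)C(C)(C)C)[C@@H]2[C@@](C)(CO[Si](c3ccccc3)(c3ccccc3)C(C)(C)C)CCC[C@@]12C | intermediate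
23 | C13 methyl ketone | CC(=O)CC[C@@H]1C(C)=C[C@@H](O[Si](C)(C)C(C)(C)C)[C@@H]2[C@@](C)(CO[Si](c3ccccc3)(c3ccccc3)C(C)(C)C)CCC[C@@]12C | intermediate
24 | trimethyl phosphonoacetate | COC(=O)CP(=O)(OC)OC | starting material
25 | bis-silyl ether of the target (13E) | COC(=O)/C=C(\C)CC[C@@H]1C(C)=C[C@@H](O[Si](C)(C)C(C)(C)C)[C@@H]2[C@@](C)(CO[Si](c3ccccc3)(c3ccccc3)C(C)(C)C)CCC[C@@]12C | intermediate
26 | CNP0149445.1 | COC(=O)/C=C(\C)CC[C@@H]1C(C)=C[C@@H](O)[C@@H]2[C@@](C)(CO)CCC[C@@]12C | target

**Totals and risks**

Total step count: 17. Longest linear sequence: 17 steps (1 to 26).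

Steps most likely to fail:

1. Step 7. The C4 radical may close ring A with poor facial selectivity (silyloxymethyl group ending axial), may be quenched by a second hydrogen atom before it cyclises, or the hydride may attack the acrylate first. The fallback sets out from 1 and comes back at 11. Carvone 1 would be methylated at C10 (LiN(iPr)2, MeI) to 6-methylcarvone F1. Its lithium enolate would be alkylated with 8 to the silyl-free keto ester F2. The isopropenyl group alone would be epoxidised with mCPBA to the epoxide F3 (both epoxide epimers are usable). Cp2TiCl (trivalent titanium, made from Cp2TiCl2 and Zn in THF) would open the epoxide homolytically to the same tertiary C4 radical, now carrying a bulky CH2OTi(Cp)2Cl group and formed without any metal hydride. This radical should close ring A 6-endo onto the acrylate and, after reduction of the ester radical and protonation, give the hydroxy ester F4. Silylation of F4 with TBDPSCl and imidazole returns to 11.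

2. Step 11. The peracid may attack C6 with poor facial selectivity, because stereoelectronically favoured axial attack on the α face competes with the sterically favoured β attack, or it may attack C8. The fallback sets out from 15 and comes back at 17. The dienol ether 15 would be photo-oxygenated (O2, tetraphenylporphyrin, visible light, CH2Cl2, −78 °C). Singlet oxygen must bond to C6 and C9 at once, and the α face of C9 is blocked by the adjacent axial C10 methyl, so the [4+2] adduct should be the β-face endoperoxide F5. Thiourea in MeOH would cleave the O–O bond, and the C9 silyl hemiketal would collapse with loss of silicon to 17.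

3. Step 15. The hindered, β-branched alkyl group may migrate too slowly from boron to the bromoacetone enolate carbon, so that bromoacetone is consumed by self-condensation. The fallback sets out from 22 and comes back at 23. The borane 22 would be oxidised (NaOH, H2O2) to the primary alcohol F6 and converted (I2, PPh3, imidazole) to the iodide F7. F7 would alkylate the sodium enolate of allyl acetoacetate (NaH, DMF, 60 °C) to the allyl β-keto ester F8. Pd(PPh3)4 (zerovalent palladium) with morpholine in THF would remove the allyl group and the carboxyl carbon under neutral conditions, giving 23.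

**Further compounds**
F1 | step 7 | 6-methylcarvone (C10-methyl, both epimers) | O=C1C(C)=CC[C@H](C(C)=C)C1C
F2 | step 7 | C10-methyl-C10-[2-(methoxycarbonyl)allyl]carvone (allyl unit trans to isopropenyl) | O=C1C(C)=CC[C@H](C(C)=C)[C@@]1(C)CC(=C)C(=O)OC
F3 | step 7 | isopropenyl epoxide of F2 (both epoxide epimers) | O=C1C(C)=CC[C@H](C2(C)CO2)[C@@]1(C)CC(=C)C(=O)OC
F4 | step 7 | 18-hydroxy trans-decalin enone C2 methyl ester (C2 epimers) | O=C1C(C)=CC[C@@H]2[C@@](C)(CO)CC(C(=O)OC)C[C@@]12C
F5 | step 11 | 6β,9β-epidioxy-9-trimethylsilyloxy-7-ene (endoperoxide) | C[Si](C)(C)O[C@]1(OO2)C(C)=C[C@@H]2[C@@H]3[C@@](C)(CO[Si](c4ccccc4)(c4ccccc4)C(C)(C)C)CCC[C@@]13C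
F6 | step 15 | C11 primary alcohol (9β-H) | OC[C@@H]1C(C)=C[C@@H](O[Si](C)(C)C(C)(C)C)[C@@H]2[C@@](C)(CO[Si](c3ccccc3)(c3ccccc3)C(C)(C)C)CCC[C@@]12C
F7 | step 15 | C11 primary iodide | IC[C@@H]1C(C)=C[C@@H](O[Si](C)(C)C(C)(C)C)[C@@H]2[C@@](C)(CO[Si](c3ccccc3)(c3ccccc3)C(C)(C)C)CCC[C@@]12C
F8 | step 15 | allyl 2-acetyl ester alkylated at C12 (C12 epimers) | CC(=O)C(C(=O)OCC=C)C[C@@H]1C(C)=C[C@@H](O[Si](C)(C)C(C)(C)C)[C@@H]2[C@@](C)(CO[Si](c3ccccc3)(c3ccccc3)C(C)(C)C)CCC[C@@]12C
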